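Locants: C1 = methyl on C2; C2=C3 alkene; ring A = C3–C7 (C5 carbinol, C6 methyl); C8 carbinol; C9 quaternary, its methyl = C9a; ring C = C9–C12, C17, C18; ring D = C12–C17; C19, C20 = methylenes of eight-membered ring B.
Retrosynthesis: C8–OH/C9–CH3 are traced back to a C8 ketone and a C9 formyl group; C3–C7 and C8–C9 are then cut together; cutting C2–C20 and a temporary C3–C8 bond gives an ynal (C1–C8) and a decalin alkyl iodide (rings C and D, C19, C20).
Enabling feature: ring A carries the oxygenated C8 on C7 next to the exocyclic C2=C3 alkylidene, so it is the Wolff ring-contraction product of a 2-alkylidene-6-diazocyclohexanone (C3 temporarily on C8); the ketene carbon C8 so formed faces the enol-ether carbon C9 on ring C.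
Forward: ring D then ring C (imine Michael/Robinson, Birch alkylation, Wittig); West chain (Sharpless epoxide, two epoxide openings); nickel alkylative cyclization (union, temporary six-membered ring); diazo transfer; photochemical key step (rings A and B); redox adjustment at C9a and C8.
Stereochemistry: C12 from the chiral imine; C17 and C18 from Birch reduction/alkylation; C5 and C6 from Sharpless epoxidation and anti epoxide opening; alkene geometry from syn alkylnickelation; C9 from equatorial attack; C7 from kinetic protonation; C8 from hydroxyl-directed reduction.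
Key step: step 18

Remark: DEC = (1S,2E,4aS,8aS)-2-(methoxymethylidene)-4a,7,7-trimethyldecahydronaphthalen-1-yl; alcohol 25 should form as both C1 epimers, which converge in step 16, and the enol ether geometry (drawn E) has no consequence.

Step 1
Reactants: 1 3,3-dimethylcyclohexan-1-one
Product: 3 2,5,5-trimethylcyclohexan-1-one (racemic), via lithium enolate 2 (not isolated)
Conditions: LiN(iPr)2, THF, −78 °C; MeI, −78 → 0 °C
Reagents that add atoms: iodomethane (CI)
Why: Kinetic deprotonation should occur at the unhindered C6 methylene (the other α-methylene is neopentyl), and methylation of the enolate gives the 2-methyl ketone, whose stereocentre is erased in step 2 (enolate alkylation).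

Step 2
Reactants: 3 2,5,5-trimethylcyclohexan-1-one
Product: 6 (S)-2,5,5-trimethyl-2-(3-oxobutyl)cyclohexan-1-one, via ketimine 4 (not isolated), via Michael adduct ketimine 5 (not isolated)
Conditions: (R)-PhCH(CH3)NH2, toluene, reflux (Dean–Stark); CH2=CHCOCH3, THF, 20 °C; 10 % aq. AcOH, 20 °C
Reagents that add atoms: but-3-en-2-one (CC(=O)C=C); water (O)
Why: The more substituted secondary enamine tautomer of the chiral ketimine should add to the enone through a chair-like aza-ene transition state on the face away from the phenyl group, which sets the quaternary centre (future C12) before hydrolysis (deracemizing imine Michael addition, first half of a Robinson annulation).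

Step 3
Reactants: 6 (S)-2,5,5-trimethyl-2-(3-oxobutyl)cyclohexan-1-one
Product: 7 (S)-4a,7,7-trimethyl-4,4a,5,6,7,8-hexahydronaphthalen-2(3H)-one
Conditions: NaOMe, MeOH, 60 °C
Reagents that add atoms: none
Why: Intramolecular aldol condensation of the methyl ketone onto the ring ketone closes ring C as the conjugated octalone (second half of the Robinson annulation).

Step 4
Reactants: 7 (S)-4a,7,7-trimethyl-4,4a,5,6,7,8-hexahydronaphthalen-2(3H)-one
Product: 9 tert-butyl 2-[(1S,4aS,8aS)-4a,7,7-trimethyl-2-oxodecahydronaphthalen-1-yl]acetate, via lithium enolate 8 (not isolated)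
Conditions: Li, NH3 (l), THF, t-BuOH (1 equiv), −78 °C; NH3 evaporated; BrCH2CO2t-Bu, THF, −78 → 0 °C
Reagents that add atoms: tert-butyl bromoacetate (CC(C)(C)OC(=O)CBr)
Why: Birch reduction protonates C17 axially to give the trans-fused enolate regiospecifically, and C-alkylation by the α-bromo ester should place the chain equatorially at C18, anti to the angular methyl (Birch reduction–enolate alkylation).

Step 5
Reactants: 9 tert-butyl 2-[(1S,4aS,8aS)-4a,7,7-trimethyl-2-oxodecahydronaphthalen-1-yl]acetate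
Product: 10 tert-butyl 2-(DEC)acetate
Conditions: Ph3P(CH2OMe)Cl, KN(SiMe3)2, THF, 0 °C; then 9, 0 → 20 °C
Reagents that add atoms: (methoxymethyl)triphenylphosphonium chloride (COC[P+](c1ccccc1)(c1ccccc1)c1ccccc1.[Cl-])
Why: The non-stabilized ylide should olefinate the ring ketone in preference to the hindered tert-butyl ester and installs C9a as an enol ether whose β-carbon C9 is the nucleophile of the key step (Wittig reaction).

Step 6
Reactants: 10 tert-butyl 2-(DEC)acetate
Product: 11 2-(DEC)ethan-1-ol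
Conditions: LiAlH4, Et2O, 0 °C
Reagents that add atoms: none
Why: Hydride reduction of the ester gives the primary alcohol and leaves the base-stable enol ether untouched (LiAlH4 ester reduction).

Step 7
Reactants: 11 2-(DEC)ethan-1-ol
Product: 12 (1S,2E,4aS,8aS)-1-(2-iodoethyl)-2-(methoxymethylidene)-4a,7,7-trimethyldecahydronaphthalene
Conditions: PPh3, I2, imidazole, CH2Cl2, 0 °C
Reagents that add atoms: iodine (II)
Why: The alcohol is converted into the primary iodide under buffered, non-acidic conditions that the enol ether should tolerate (Appel-type iodination).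

Step 8
Reactants: 13 (E)-but-2-en-1-ol
Product: 14 [(2R,3R)-3-methyloxiran-2-yl]methanol
Conditions: Ti(OiPr)4 (cat.), D-(−)-diethyl tartrate, t-BuOOH, 4 Å molecular sieves, CH2Cl2, −20 °C
Reagents that add atoms: tert-butyl hydroperoxide (CC(C)(C)OO)
Why: The titanium–D-tartrate complex delivers oxygen to the face of the allylic alcohol that gives the (2R,3R)-epoxide, the source of C5 and C6 (Sharpless asymmetric epoxidation).

Step 9
Reactants: 14 [(2R,3R)-3-methyloxiran-2-yl]methanol
Product: 15 (2S,3R)-3-methylpent-4-ene-1,2-diol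
Conditions: CH2=CHMgBr, CuI (10 mol %), THF, −40 → −20 °C
Reagents that add atoms: vinylmagnesium bromide (C=C[Mg]Br)
Why: The vinyl cuprate should open the epoxide at C3, remote from the hydroxymethyl group, with inversion, which gives the syn relation of the C5 oxygen and the C6 methyl (copper-catalysed SN2 epoxide opening).

Step 10
Reactants: 15 (2S,3R)-3-methylpent-4-ene-1,2-diol
Product: 17 (2S)-2-[(2R)-but-3-en-2-yl]oxirane, via primary tosylate 16 (not isolated)
Conditions: NaH, THF, 0 °C; 1-(p-toluenesulfonyl)imidazole, 0 → 20 °C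
Reagents that add atoms: none
Why: Selective sulfonylation of the primary hydroxyl and displacement by the secondary alkoxide give the terminal epoxide with the carbinol configuration intact (intramolecular Williamson reaction).

Step 11
Reactants: 17 (2S)-2-[(2R)-but-3-en-2-yl]oxirane
Product: 18 (3R,4R)-3-methyloct-1-en-6-yn-4-ol
Conditions: propyne, n-BuLi, THF, −78 °C; BF3·OEt2; then 17, −78 °C
Reagents that add atoms: propyne (CC#C)
Why: The lithium acetylide opens the BF3-activated epoxide at its methylene carbon and so attaches C1–C3 to the stereodiad (BF3-mediated alkynylation of an epoxide).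

Step 12
Reactants: 18 (3R,4R)-3-methyloct-1-en-6-yn-4-ol
Product: 19 tert-butyldimethyl{[(3R,4R)-3-methyloct-1-en-6-yn-4-yl]oxy}silane
Conditions: t-BuMe2SiCl, imidazole, DMF, 20 °C
Reagents that add atoms: tert-butyl(chloro)dimethylsilane (CC(C)(C)[Si](C)(C)Cl)
Why: The C5 hydroxyl is masked so that it cannot quench the organozinc reagent or trap the ketene later (silyl ether formation).

Step 13
Reactants: 19 tert-butyldimethyl{[(3R,4R)-3-methyloct-1-en-6-yn-4-yl]oxy}silane
Product: 21 (3R,4R)-4-[(tert-butyldimethylsilyl)oxy]-3-methyloct-6-yn-1-ol, via alkylborane 20 (not isolated)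
Conditions: 9-BBN, THF, 0 → 20 °C; NaOH, H2O2, 0 °C
Reagents that add atoms: hydrogen peroxide (OO)
Why: The bulky borane should add to the monosubstituted alkene in the anti-Markovnikov sense much faster than to the internal alkyne, and oxidation gives the C8 alcohol (hydroboration–oxidation).

Step 14
Reactants: 21 (3R,4R)-4-[(tert-butyldimethylsilyl)oxy]-3-methyloct-6-yn-1-ol
Product: 22 (3R,4R)-4-[(tert-butyldimethylsilyl)oxy]-3-methyloct-6-ynal
Conditions: Dess–Martin periodinane, pyridine, CH2Cl2, 0 °C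
Reagents that add atoms: none
Why: Mild buffered oxidation gives the aldehyde without touching the alkyne or the silyl ether (Dess–Martin oxidation).

Step 15
Reactants: 12 (1S,2E,4aS,8aS)-1-(2-iodoethyl)-2-(methoxymethylidene)-4a,7,7-trimethyldecahydronaphthalene; 22 (3R,4R)-4-[(tert-butyldimethylsilyl)oxy]-3-methyloct-6-ynal
Product: 25 (2Z,4R,5R)-4-[(tert-butyldimethylsilyl)oxy]-5-methyl-2-[4-(DEC)butan-2-ylidene]cyclohexan-1-ol (C1 epimers), via alkyllithium 23 (not isolated), via alkylzinc chloride 24 (not isolated)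
Conditions: 12, t-BuLi, Et2O/pentane, −78 °C; ZnCl2, THF, −78 → 0 °C; then 22, Ni(cod)2 (10 mol %), THF, 0 °C
Reagents that add atoms: none
Why: Zerovalent nickel couples aldehyde and alkyne to an oxanickelacycle, and transmetalation from zinc with reductive elimination delivers C20 to C2 cis to the new C3–C8 bond, which fixes the tetrasubstituted alkene geometry and builds the temporary six-membered ring (nickel-catalysed alkylative cyclization of an ynal with an organozinc).

Step 16
Reactants: 25 (2Z,4R,5R)-4-[(tert-butyldimethylsilyl)oxy]-5-methyl-2-[4-(DEC)butan-2-ylidene]cyclohexan-1-ol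
Product: 26 (2Z,4R,5R)-4-[(tert-butyldimethylsilyl)oxy]-5-methyl-2-[4-(DEC)butan-2-ylidene]cyclohexan-1-one
Conditions: Dess–Martin periodinane, pyridine, CH2Cl2, 0 °C
Reagents that add atoms: none
Why: Both epimeric allylic alcohols are oxidized to the same 2-alkylidene ketone under buffered conditions that should preserve the enol ether and the alkene geometry (Dess–Martin oxidation).

Step 17
Reactants: 26 (2Z,4R,5R)-4-[(tert-butyldimethylsilyl)oxy]-5-methyl-2-[4-(DEC)butan-2-ylidene]cyclohexan-1-one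
Product: 28 (3R,4R,6Z)-4-[(tert-butyldimethylsilyl)oxy]-2-diazo-3-methyl-6-[4-(DEC)butan-2-ylidene]cyclohexan-1-one, via trifluoroacetyl ketone 27 (not isolated)
Conditions: LiN(SiMe3)2, THF, −78 °C; CF3CO2CH2CF3; then MeSO2N3, Et3N, H2O, MeCN, 20 °C
Reagents that add atoms: methanesulfonyl azide (CS(=O)(=O)N=[N+]=[N-])
Why: Kinetic enolization occurs at the α′-methylene C7, trifluoroacetylation activates it, and the sulfonyl azide transfers the diazo group with loss of the trifluoroacetyl group (detrifluoroacetylative, Regitz-type diazo transfer).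

Step 18
Reactants: 28 (3R,4R,6Z)-4-[(tert-butyldimethylsilyl)oxy]-2-diazo-3-methyl-6-[4-(DEC)butan-2-ylidene]cyclohexan-1-one
Product: 31 tetracyclic keto aldehyde (skeleton of 36 with C5–OSiMe2t-Bu, C8 ketone and C9 formyl; C5, C6, C7, C9, C12, C17, C18 as in 36), via vinylketene 29 (not isolated), via cyclobutanone 30 (not isolated)
Conditions: hν (440 nm LEDs), benzene (0.002 M), 20 °C; then 1 M aq. HCl, THF, 0 °C
Reagents that add atoms: water (O)
Why: Proposed new method: excitation of the s-cis-locked α-diazo ketone expels N2 with concerted 1,2-shift of the only migratable group, alkylidene carbon C3, from C8 to C7 (Wolff ring contraction), which forms C3–C7, turns the temporary cyclohexanone into ring A and gives a vinylketene whose electrophilic carbon C8 is held by the (Z)-alkene within reach of the enol ether; C9 then adds to C8 in the ketene plane and the zwitterion closes C7–C9a to a 3-methoxycyclobutanone, which the aqueous acid opens again by push–pull cleavage of C7–C9a. The closest known reaction types are the photochemical Wolff ring contraction of cyclic 2-diazo ketones, vinylketene formation from α′-diazo enones and ketene–enol ether [2+2] cycloadditions; the new element is the intramolecular capture that closes a ring of eight. Ring A arises by ring contraction through the 1,2-alkenyl shift, ring B by an eight-membered polar ring closure (C9 onto C8) that is completed as a bridged [2+2] and released by fragmentation of the cyclobutanone. C9 is set by attack of C8 on the equatorial face of the exocyclic enol ether, so that C8 becomes equatorial and C9a axial, and C7 is set in the acid stage by kinetic α-protonation of the dienol on the face opposite the C6 methyl and the departing C9a. The step needs the Wolff shift instead of carbene 1,2-hydrogen shift or enone isomerization, which the cyclic s-cis diazo ketone and 440 nm light that the enone does not absorb should secure, and it needs C8–C9 capture instead of ketene dimerization or hydration, which high dilution, dry solvent and the enol ether being the only nucleophilic alkene should secure.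

Step 19
Reactants: 31 tetracyclic keto aldehyde
Product: 32 hydroxy ketone (31 with C9–CH2OH in place of C9–CHO)
Conditions: NaBH4, MeOH/CH2Cl2, −78 °C
Reagents that add atoms: none
Why: At low temperature borohydride should reduce the neopentyl aldehyde much faster than the ketone, which is flanked by a tertiary and a quaternary carbon (chemoselective hydride reduction).

Step 20
Reactants: 32 hydroxy ketone
Product: 33 diol (C8–OH configured as in 36, C9–CH2OH, C5–OSiMe2t-Bu)
Conditions: Me4NBH(OAc)3, MeCN/AcOH, −20 °C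
Reagents that add atoms: none
Why: Ligand exchange ties the borohydride to the axial hydroxymethyl oxygen, so hydride is delivered intramolecularly to the face of the C8 carbonyl syn to C9a and the new C8–H ends cis to the future C9 methyl (Evans–Saksena hydroxyl-directed reduction).

Step 21
Reactants: 33 diol
Product: 34 primary O-phenyl thionocarbonate of 33 (C9–CH2OC(S)OPh)
Conditions: PhOC(S)Cl, pyridine, DMAP (cat.), CH2Cl2, 0 °C
Reagents that add atoms: O-phenyl carbonochloridothioate (S=C(Cl)Oc1ccccc1)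
Why: The primary hydroxyl should be thioacylated in preference to the secondary C8 hydroxyl, which sits next to a quaternary centre (thionocarbonate formation for Barton–McCombie deoxygenation).

Step 22
Reactants: 34 primary O-phenyl thionocarbonate
Product: 35 C5 tert-butyldimethylsilyl ether of 36
Conditions: Bu3SnH, AIBN (cat.), toluene, 110 °C
Reagents that add atoms: none
Why: Stannyl radical addition to the thiocarbonyl and β-scission give the primary C9a radical, which takes hydrogen from the tin hydride and leaves the C9 methyl group without an SN2 step at the neopentyl carbon (Barton–McCombie deoxygenation).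

Step 23
Reactants: 35 C5 tert-butyldimethylsilyl ether of 36
Product: 36 target diol CNP0213887.1
Conditions: Bu4NF, THF, 50 °C
Reagents that add atoms: none
Why: Fluoride cleaves the silyl ether and releases the C5 hydroxyl to give the target (desilylation).

Compound list
1 | 3,3-dimethylcyclohexan-1-one | CC1(C)CCCC(=O)C1 | starting material
2 | lithium 5,5-dimethylcyclohex-1-en-1-olate | [Li+].[O-]C1=CCCC(C)(C)C1 | intermediate
3 | 2,5,5-trimethylcyclohexan-1-one (racemic) | CC1CCC(C)(C)CC1=O | intermediate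
4 | 2,5,5-trimethyl-N-[(1R)-1-phenylethyl]cyclohexan-1-imine (C2 epimers) | CC1CCC(C)(C)CC1=N[C@H](C)c1ccccc1 | intermediate
5 | 4-[(1S)-1,4,4-trimethyl-2-{[(1R)-1-phenylethyl]imino}cyclohexyl]butan-2-one | CC(=O)CC[C@]1(C)CCC(C)(C)CC1=N[C@H](C)c1ccccc1 | intermediate
6 | (S)-2,5,5-trimethyl-2-(3-oxobutyl)cyclohexan-1-one | CC(=O)CC[C@]1(C)CCC(C)(C)CC1=O | intermediate
7 | (S)-4a,7,7-trimethyl-4,4a,5,6,7,8-hexahydronaphthalen-2(3H)-one | O=C1CC[C@]2(C)CCC(C)(C)CC2=C1 | intermediate
8 | lithium (4aS,8aS)-4a,7,7-trimethyl-3,4,4a,5,6,7,8,8a-octahydronaphthalen-2-olate | [Li+].[O-]C1CC[C@]2(C)CCC(C)(C)C[C@H]2C=1 | intermediate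
9 | tert-butyl 2-[(1S,4aS,8aS)-4a,7,7-trimethyl-2-oxodecahydronaphthalen-1-yl]acetate | O=C1CC[C@]2(C)CCC(C)(C)C[C@H]2[C@@H]1CC(=O)OC(C)(C)C | intermediate
10 | tert-butyl 2-(DEC)acetate | CO/C=C1\CC[C@]2(C)CCC(C)(C)C[C@H]2[C@@H]1CC(=O)OC(C)(C)C | intermediate
11 | 2-(DEC)ethan-1-ol | CO/C=C1\CC[C@]2(C)CCC(C)(C)C[C@H]2[C@@H]1CCO | intermediate
12 | (1S,2E,4aS,8aS)-1-(2-iodoethyl)-2-(methoxymethylidene)-4a,7,7-trimethyldecahydronaphthalene | CO/C=C1\CC[C@]2(C)CCC(C)(C)C[C@H]2[C@@H]1CCI | intermediate
13 | (E)-but-2-en-1-ol | C/C=C/CO | starting material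
14 | [(2R,3R)-3-methyloxiran-2-yl]methanol | OC[C@H]1O[C@@H]1C | intermediate
15 | (2S,3R)-3-methylpent-4-ene-1,2-diol | OC[C@@H](O)[C@H](C)C=C | intermediate
16 | (2S,3R)-2-hydroxy-3-methylpent-4-en-1-yl 4-methylbenzenesulfonate | Cc1ccc(cc1)S(=O)(=O)OC[C@@H](O)[C@H](C)C=C | intermediate
17 | (2S)-2-[(2R)-but-3-en-2-yl]oxirane | C1O[C@H]1[C@H](C)C=C | intermediate
18 | (3R,4R)-3-methyloct-1-en-6-yn-4-ol | CC#CC[C@@H](O)[C@H](C)C=C | intermediate
19 | tert-butyldimethyl{[(3R,4R)-3-methyloct-1-en-6-yn-4-yl]oxy}silane | CC#CC[C@@H](O[Si](C)(C)C(C)(C)C)[C@H](C)C=C | intermediate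
20 | 9-{(3R,4R)-4-[(tert-butyldimethylsilyl)oxy]-3-methyloct-6-yn-1-yl}-9-borabicyclo[3.3.1]nonane | CC#CC[C@@H](O[Si](C)(C)C(C)(C)C)[C@H](C)CCB1C2CCCC1CCC2 | intermediate
21 | (3R,4R)-4-[(tert-butyldimethylsilyl)oxy]-3-methyloct-6-yn-1-ol | CC#CC[C@@H](O[Si](C)(C)C(C)(C)C)[C@H](C)CCO | intermediate
22 | (3R,4R)-4-[(tert-butyldimethylsilyl)oxy]-3-methyloct-6-ynal | CC#CC[C@@H](O[Si](C)(C)C(C)(C)C)[C@H](C)CC=O | intermediate
23 | [2-(DEC)ethyl]lithium | CO/C=C1\CC[C@]2(C)CCC(C)(C)C[C@H]2[C@@H]1CC[Li] | intermediate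
24 | [2-(DEC)ethyl]zinc chloride | CO/C=C1\CC[C@]2(C)CCC(C)(C)C[C@H]2[C@@H]1CC[Zn]Cl | intermediate
25 | (2Z,4R,5R)-4-[(tert-butyldimethylsilyl)oxy]-5-methyl-2-[4-(DEC)butan-2-ylidene]cyclohexan-1-ol (both C1 epimers) | CO/C=C1\CC[C@]2(C)CCC(C)(C)C[C@H]2[C@@H]1CC/C(C)=C3/C[C@@H](O[Si](C)(C)C(C)(C)C)[C@H](C)CC3O | intermediate
26 | (2Z,4R,5R)-4-[(tert-butyldimethylsilyl)oxy]-5-methyl-2-[4-(DEC)butan-2-ylidene]cyclohexan-1-one | CO/C=C1\CC[C@]2(C)CCC(C)(C)C[C@H]2[C@@H]1CC/C(C)=C3/C[C@@H](O[Si](C)(C)C(C)(C)C)[C@H](C)CC3=O | intermediate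
27 | 6-(trifluoroacetyl) derivative of 26 (enolized at C6) | CO/C=C1\CC[C@]2(C)CCC(C)(C)C[C@H]2[C@@H]1CC/C(C)=C3/C[C@@H](O[Si](C)(C)C(C)(C)C)[C@H](C)C(C(=O)C(F)(F)F)C3=O | intermediate
28 | (3R,4R,6Z)-4-[(tert-butyldimethylsilyl)oxy]-2-diazo-3-methyl-6-[4-(DEC)butan-2-ylidene]cyclohexan-1-one | CO/C=C1\CC[C@]2(C)CCC(C)(C)C[C@H]2[C@@H]1CC/C(C)=C3/C[C@@H](O[Si](C)(C)C(C)(C)C)[C@H](C)C(=[N+]=[N-])C3=O | intermediate
29 | {(2Z,4R,5R)-4-[(tert-butyldimethylsilyl)oxy]-5-methyl-2-[4-(DEC)butan-2-ylidene]cyclopentylidene}methanone (vinylketene) | CO/C=C1\CC[C@]2(C)CCC(C)(C)C[C@H]2[C@@H]1CC/C(C)=C3/C[C@@H](O[Si](C)(C)C(C)(C)C)[C@H](C)C3=C=O | intermediate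
30 | bridged 3-methoxycyclobutanone (C8 carbonyl, four-membered ring C7–C8–C9–C9a, C9a–OMe; rings A and B closed, C5–OSiMe2t-Bu) | C/C1=C2\C[C@@H](O[Si](C)(C)C(C)(C)C)[C@H](C)[C@@]23C(=O)[C@]4(CC[C@]5(C)CCC(C)(C)C[C@H]5[C@@H]4CC1)[C@@H]3OC | intermediate
31 | tetracyclic keto aldehyde (C5–OSiMe2t-Bu, C8 ketone, C9 formyl) | C/C1=C2\C[C@@H](O[Si](C)(C)C(C)(C)C)[C@H](C)[C@@H]2C(=O)[C@@]2(C=O)CC[C@]3(C)CCC(C)(C)C[C@H]3[C@@H]2CC1 | intermediate
32 | hydroxy ketone (C5–OSiMe2t-Bu, C8 ketone, C9–CH2OH) | C/C1=C2\C[C@@H](O[Si](C)(C)C(C)(C)C)[C@H](C)[C@@H]2C(=O)[C@@]2(CO)CC[C@]3(C)CCC(C)(C)C[C@H]3[C@@H]2CC1 | intermediate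
33 | diol (C5–OSiMe2t-Bu, (8R)-OH, C9–CH2OH) | C/C1=C2\C[C@@H](O[Si](C)(C)C(C)(C)C)[C@H](C)[C@@H]2[C@@H](O)[C@@]2(CO)CC[C@]3(C)CCC(C)(C)C[C@H]3[C@@H]2CC1 | intermediate
34 | primary O-phenyl thionocarbonate of 33 | C/C1=C2\C[C@@H](O[Si](C)(C)C(C)(C)C)[C@H](C)[C@@H]2[C@@H](O)[C@@]2(COC(=S)Oc3ccccc3)CC[C@]3(C)CCC(C)(C)C[C@H]3[C@@H]2CC1 | intermediate
35 | C5 tert-butyldimethylsilyl ether of 36 | C/C1=C2\C[C@@H](O[Si](C)(C)C(C)(C)C)[C@H](C)[C@@H]2[C@@H](O)[C@@]2(C)CC[C@]3(C)CCC(C)(C)C[C@H]3[C@@H]2CC1 | intermediate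
36 | CNP0213887.1 (5,8-diol) | C/C1=C2\C[C@@H](O)[C@H](C)[C@@H]2[C@@H](O)[C@@]2(C)CC[C@]3(C)CCC(C)(C)C[C@H]3[C@@H]2CC1 | target

Total step count: 23. Longest linear sequence: 16 steps (steps 8–14, then 15–23; the branch through steps 1–7 is equally long).

Steps most likely to fail:

Step 18. The ketene may be lost to dimerization or hydration before the eight-membered ring closes, the carbene may undergo 1,2-hydrogen shift, or protonation at C7 may occur on the wrong face. Fallback from 28 back to 31 by known reactions: photolysis of 28 in methanol (Wolff ring contraction with capture of ketene 29 by the solvent) should give methyl (2Z,4R,5R)-4-[(tert-butyldimethylsilyl)oxy]-5-methyl-2-[4-(DEC)butan-2-ylidene]cyclopentane-1-carboxylate F1; iBu2AlH at −78 °C reduces it to the corresponding carbaldehyde F2; BF3·OEt2 then promotes the intramolecular Mukaiyama-type aldol addition of the enol ether to the aldehyde (eight-membered ring closure) to give, after aqueous work-up, the 8-hydroxy analogue of 31 F3; Dess–Martin oxidation of F3 returns the route to 31.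

Step 15. β-Hydride elimination from the alkylnickel intermediate (hydrogen transfer in place of alkyl transfer) or slow zinc-to-nickel transmetalation may suppress the alkylative pathway. Fallback from 12 and 18 back to 25: Mg in THF converts 12 into [2-(DEC)ethyl]magnesium iodide F4, which is added across the alkyne of 18 under Fe(acac)3 catalysis (hydroxyl-directed syn-carbomagnesiation); quenching with 1,2-diiodoethane should give (3R,4R,6Z)-6-iodo-3,7-dimethyl-9-(DEC)nona-1,6-dien-4-ol F5. Silylation (t-BuMe2SiCl, imidazole) gives its tert-butyldimethylsilyl ether F6, hydroboration–oxidation (9-BBN; NaOH, H2O2) the primary alcohol F7 and Dess–Martin oxidation the aldehyde F8, which an intramolecular Nozaki–Hiyama–Kishi reaction (CrCl2, NiCl2 cat., DMF) closes to 25.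

Step 21. Thioacylation may occur at the secondary C8 hydroxyl, or fragmentation to the primary neopentyl radical in step 22 may be too slow. Fallback from 33 back to 35: selective oxidation of the primary hydroxyl (TEMPO, PhI(OAc)2, CH2Cl2) should give the C9-formyl analogue of 35 F9; its tosylhydrazone F10 (TsNHNH2, THF) is reduced with catecholborane and decomposed with NaOAc·3H2O (Caglioti-type reduction) to 35.

Further compounds
F1 | step 18 | methyl (2Z,4R,5R)-4-[(tert-butyldimethylsilyl)oxy]-5-methyl-2-[4-(DEC)butan-2-ylidene]cyclopentane-1-carboxylate (C1 as C7 of 36) | CO/C=C1\CC[C@]2(C)CCC(C)(C)C[C@H]2[C@@H]1CC/C(C)=C3/C[C@@H](O[Si](C)(C)C(C)(C)C)[C@H](C)[C@@H]3C(=O)OC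
F2 | step 18 | (2Z,4R,5R)-4-[(tert-butyldimethylsilyl)oxy]-5-methyl-2-[4-(DEC)butan-2-ylidene]cyclopentane-1-carbaldehyde | CO/C=C1\CC[C@]2(C)CCC(C)(C)C[C@H]2[C@@H]1CC/C(C)=C3/C[C@@H](O[Si](C)(C)C(C)(C)C)[C@H](C)[C@@H]3C=O
F3 | step 18 | 8-hydroxy analogue of 31 (C8 epimers) | C/C1=C2\C[C@@H](O[Si](C)(C)C(C)(C)C)[C@H](C)[C@@H]2C(O)[C@@]2(C=O)CC[C@]3(C)CCC(C)(C)C[C@H]3[C@@H]2CC1
F4 | step 15 | [2-(DEC)ethyl]magnesium iodide | CO/C=C1\CC[C@]2(C)CCC(C)(C)C[C@H]2[C@@H]1CC[Mg]I
F5 | step 15 | (3R,4R,6Z)-6-iodo-3,7-dimethyl-9-(DEC)nona-1,6-dien-4-ol | CO/C=C1\CC[C@]2(C)CCC(C)(C)C[C@H]2[C@@H]1CC/C(C)=C(\I)C[C@@H](O)[C@H](C)C=C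
F6 | step 15 | tert-butyldimethylsilyl ether of F5 | CO/C=C1\CC[C@]2(C)CCC(C)(C)C[C@H]2[C@@H]1CC/C(C)=C(\I)C[C@@H](O[Si](C)(C)C(C)(C)C)[C@H](C)C=C
F7 | step 15 | (3R,4R,6Z)-4-[(tert-butyldimethylsilyl)oxy]-6-iodo-3,7-dimethyl-9-(DEC)non-6-en-1-ol | CO/C=C1\CC[C@]2(C)CCC(C)(C)C[C@H]2[C@@H]1CC/C(C)=C(\I)C[C@@H](O[Si](C)(C)C(C)(C)C)[C@H](C)CCO
F8 | step 15 | (3R,4R,6Z)-4-[(tert-butyldimethylsilyl)oxy]-6-iodo-3,7-dimethyl-9-(DEC)non-6-enal | CO/C=C1\CC[C@]2(C)CCC(C)(C)C[C@H]2[C@@H]1CC/C(C)=C(\I)C[C@@H](O[Si](C)(C)C(C)(C)C)[C@H](C)CC=O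
F9 | step 21 | C9-formyl analogue of 35 | C/C1=C2\C[C@@H](O[Si](C)(C)C(C)(C)C)[C@H](C)[C@@H]2[C@@H](O)[C@@]2(C=O)CC[C@]3(C)CCC(C)(C)C[C@H]3[C@@H]2CC1
F10 | step 21 | 4-methylbenzenesulfonylhydrazone of F9 | C/C1=C2\C[C@@H](O[Si](C)(C)C(C)(C)C)[C@H](C)[C@@H]2[C@@H](O)[C@@]2(/C=N/NS(=O)(=O)c3ccc(C)cc3)CC[C@]3(C)CCC(C)(C)C[C@H]3[C@@H]2CC1
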